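If Z decayed with one fixed time constant, the pseudo-first-order case, then H, minus the natural log of the fraction of Z left, would count elapsed time constants and grow in step with time t. We test that on two earlier runs, with Z the monomer, G the monomer in chains and D the initiator as charged.

| flask | Z | D | temperature | remark | time |
|---|---|---|---|---|---|
| zeta | 0.35 M | 1.9 mol% | 79 °C | run made earlier |  |
| gamma | 0.55 M | 1.9 mol% | 87 °C | run made earlier |  |
| Friday's | 0.25 M | 1.9 mol% | 75 °C |  | 40 min |
| Sunday's | 0.25 M | 1.9 mol% | 90 °C |  | 40 min |

| run | time / min | G / % | Z / % |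
|---|---|---|---|
| zeta | 3.00 | 0 | 100.2 |
| zeta | 6.00 | 0.8 | 99.7 |
| zeta | 12.0 | 1.2 | 100.4 |
| zeta | 20.0 | 4.1 | 95.3 |
| zeta | 40.0 | 21.4 | 78.6 |
| gamma | 4.00 | 0.8 | 99.1 |
| gamma | 8.00 | 4.1 | 95.4 |
| gamma | 15.0 | 19.5 | 80.0 |
| gamma | 20.0 | 36.7 | 64.2 |

(readings scatter by 0.5 percentage points)

- the flask that comes out highest in amount of G, in percent of the Z charged, or "all alike" when all lie within 1.5 percentage points (Friday's / Sunday's / all alike)
- G at the end, in percent of the Z charged, Friday's
- G at the end, in percent of the Z charged, Sunday's

Zeta's last reading holds G 21.4% and Z 78.6%, so what Z loses stands as G. But H does not grow in step with t. In zeta, between 20.0 min and 40.0 min, H grows 5.75 times. That reads 2.52 for n, the time exponent: the slope of ln H against ln t. Gamma reads 2.61, so we freeze n.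

With n frozen, a flask whose clock runs s times zeta's has s^n times zeta's H. Gamma reaches G 4.1% at 8.00 min, and zeta reaches 4.1% at 20.0 min, so s reads 2.50. But gamma is hotter and richer in Z, so this speed does not separate the two settings.

The forecast says Sunday's, with 6% for Friday's and 80% for Sunday's, where it warns "this is an extrapolation and depends strongly on a", a being its exponent on concentration. Through n, we reckon those figures as s of 0.583 and 2.12. We accept its order but hold Sunday's figure loosely, since at frozen n a clock twice as fast multiplies H by 5.74.

Sunday's ends at G 60.0% and Friday's at 5.42%, so Sunday's stands highest, and the forecast's Sunday figure lies 20 percentage points above. The flasks ran by this scheme, with Q the initiator that D turns into and L the living end: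

    Z + Q → L + G (k = 0.0660 L mol⁻¹ min⁻¹, Ea = 92.0 kJ mol⁻¹)
    Z + L → G + L, rate k2*[L]*[Z] (k = 36.0 L mol⁻¹ min⁻¹, Ea = 55.0 kJ mol⁻¹)
    D → Q (k = 0.0780 min⁻¹, Ea = 100 kJ mol⁻¹)
    (constants at 90 °C)

Zeta moved to Sunday's temperature with its amount kept reaches 78.6%; with Sunday's amount too, it reaches 60.0%. Through n, Sunday's end reads s = 1.70, against the 2.12 we reckoned from the forecast's figure. Friday's end of 5.42% reads s = 0.560.

The data stem from a simulated flask with made-up constants; noise was put on by code.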